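**Plan**

1. Numbering: C1/C10 are the ring-fusion CH carbons; C2=C3 carries C15 (CH2OH) on C3; C4 is the hemiketal carbon; C5=C6; C7 (Me, O); C8 (acyloxy CH); C9 (CH2); C11(Me)=C12; C13; C14 (iPr).
2. Enabling feature: in the 2,5-dihydrofuran ring (C4, C5, C6, C7, O) the hemiketal carbon C4, the cis C5=C6 bond and the tertiary C7–O bond form a cis-2-ene-1,4-dioxygenated unit across the ten-membered carbocycle, which is what O2 leaves after adding to a C4=C5–C6=C7 diene.
3. Retrosynthetic cuts, in order: the C8–O ester; C4–O and C7–O (a 1,2-dioxine from O2, opened by Kornblum–DeLaMare, with C2=C3 stored as C2–OAc/C3–H so that no triene exists); C5–C6 (ring-closing Suzuki coupling); C2–C3, C7–C8 and C7–CH3 (arm building); C1–C2 and C10–C9 (ketene [2+2] on α-phellandrene).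
4. Forward order: cyclohexene core with two cis arms → C1 arm (C2–C5) → C10 arm (C8–C6 alkenyl iodide) → six-membered oxaborinine → ten-membered Z,Z-diene → 1,2-dioxine → dihydrofuran hemiketal → urocanate.
5. Stereochemistry: C14 from (R)-α-phellandrene; C1 and C10 from ketene addition anti to isopropyl; C8 from (S)-Alpine-Borane; C7 from hydroxyl-directed outer-face oxygen addition, with C4 following through the bridge; both Z alkenes from anti-carbomagnesiation and a six-membered boronate; C2/C3 are temporary, catalyst-set centres.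

Key step: step 19

Assumption: (S)-SEGPHOS is taken as the ligand antipode that gives the anti-(2R,3R) diol 11; C2 and C3 are temporary centres (both erased in step 20), so the antipode would simply be exchanged if a model alcohol showed the opposite sense.

**Route**

Step 1
Reactants: 1 (R)-(−)-α-phellandrene; 2 trichloroacetyl chloride
Product: 4 8,8-dichloro-2-methyl-5-(propan-2-yl)bicyclo[4.2.0]oct-2-en-7-one (cis-fused; C=O on C1; CCl2 on C10; anti to isopropyl), via dichloroketene 3 (not isolated)
Conditions: Zn (activated), Et2O, ultrasound, 15–20 °C, slow addition of 2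
Reagents that add atoms: none
Why: Zinc strips chlorine from 2 to give dichloroketene, whose thermal ketene–alkene [2+2] cycloaddition should engage the less substituted C=C of the diene on the face anti to the isopropyl group with the carbonyl carbon bonding to the diene terminus, so C1 and C10 are set cis to each other and trans to the C14 isopropyl by substrate control.

Step 2
Reactants: 4 dichlorocyclobutanone
Product: 5 2-methyl-5-(propan-2-yl)bicyclo[4.2.0]oct-2-en-7-one
Conditions: Zn, AcOH, rt → 50 °C
Reagents that add atoms: none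
Why: Zinc in acetic acid reductively removes both α-chlorines of the α,α-dichlorocyclobutanone (dissolving-metal dehalogenation) without touching the ring-fusion centres or the trisubstituted alkene.

Step 3
Reactants: 5 cyclobutanone
Product: 7 methyl 2-(2,2-dimethoxyethyl)-3-methyl-6-(propan-2-yl)cyclohex-3-ene-1-carboxylate (ester on C1; acetal arm on C10), via enaminone 6 (not isolated)
Conditions: t-BuOCH(NMe2)2, 60 °C; evaporate; TsOH·H2O, MeOH, 65 °C
Reagents that add atoms: tert-butoxybis(dimethylamino)methane, CN(C)C(OC(C)(C)C)N(C)C; methanol, CO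
Why: Bredereck aminomethylenation of the only α-CH2 gives a vinylogous amide, and acid methanolysis then opens the strained β-dicarbonyl equivalent by retro-Claisen cleavage, which should leave the methyl ester on C1 and a dimethyl-acetal-terminated two-carbon arm (C9–C8) on C10 with both stereocentres intact.

Step 4
Reactants: 7 ester acetal
Product: 8 [2-(2,2-dimethoxyethyl)-3-methyl-6-(propan-2-yl)cyclohex-3-en-1-yl]methanol
Conditions: LiAlH4, THF, 0 °C
Reagents that add atoms: none
Why: LiAlH4 reduces the ester to the primary alcohol (hydride reduction) while the acetal and the alkene are inert.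

Step 5
Reactants: 8 primary alcohol; 9 4-vinyl-1,3-dioxolan-2-one (vinyl ethylene carbonate)
Product: 11 anti-(2R,3R)-diol (C2 secondary OH; C3 bearing CH2OH = C15 plus a vinyl group = C4), via cyclohexenecarbaldehyde 10 (not isolated)
Conditions: 9 (2 equiv), [Ir(cod)Cl]2 (2.5 mol%), (S)-SEGPHOS (5 mol%), 4-cyano-3-nitrobenzoic acid (10 mol%), K3PO4 (cat.), THF, 90 °C
Reagents that add atoms: none
Why: Iridium-catalysed transfer-hydrogenative carbonyl (hydroxymethyl)allylation (Krische allylation): the catalyst dehydrogenates the alcohol to aldehyde 10, ionises 9 with loss of CO2 to a (hydroxymethyl)allyl-iridium species and adds it through a closed six-membered transition state in a redox-neutral cycle, the (E)-σ-allyl giving the anti relationship and the chiral ligand fixing the temporary C2 and C3 centres, while the buffered medium spares the acetal.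

Step 6
Reactants: 11 diol
Product: 12 C15 tert-butyldiphenylsilyl ether of 11 (C2–OH free)
Conditions: TBDPSCl, imidazole, CH2Cl2, 0 °C
Reagents that add atoms: tert-butyl(chloro)diphenylsilane, CC(C)(C)[Si](Cl)(c1ccccc1)c1ccccc1
Why: The primary C15 hydroxyl should be silylated far faster than the hindered secondary C2 hydroxyl (selective silyl ether formation).

Step 7
Reactants: 12 mono-silyl ether
Product: 13 C2 p-methoxybenzyl ether of 12
Conditions: NaH, PMBCl, Bu4NI (cat.), THF/DMF, 0 °C → rt
Reagents that add atoms: 4-methoxybenzyl chloride, COc1ccc(CCl)cc1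
Why: Williamson etherification of the C2 alkoxide installs a PMB group that survives acid and Grignard reagents and later leaves under neutral oxidative conditions, the TBDPS group staying on the less hindered primary oxygen.

Step 8
Reactants: 13 acetal
Product: 14 C8 aldehyde (C10–CH2–CHO)
Conditions: PPTS (cat.), acetone/H2O, 50 °C
Reagents that add atoms: water, O
Why: Mild acid-catalysed acetal hydrolysis unmasks the C8 aldehyde while the PMB and TBDPS ethers and both alkenes persist, and the aldehyde has no α-stereocentre to epimerise.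

Step 9
Reactants: 14 aldehyde; 15 ethynylmagnesium bromide
Product: 16 propargylic alcohol (C8 epimer mixture)
Conditions: THF, −78 → 0 °C
Reagents that add atoms: none
Why: 1,2-Addition of the alkynyl Grignard reagent to the aldehyde forms the C7–C8 bond, and the C8 epimer mixture is inconsequential because step 10 erases the centre.

Step 10
Reactants: 16 propargylic alcohol
Product: 17 terminal ynone (C8 ketone)
Conditions: Dess–Martin periodinane, NaHCO3, CH2Cl2, 0 °C → rt
Reagents that add atoms: none
Why: Dess–Martin oxidation gives the terminal ynone under buffered, non-nucleophilic conditions that avoid conjugate addition to it.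

Step 11
Reactants: 17 ynone
Product: 18 (8S)-propargylic alcohol
Conditions: (S)-Alpine-Borane (B-isopinocampheyl-9-BBN from (−)-α-pinene), THF, rt; then CH3CHO; ethanolamine
Reagents that add atoms: none
Why: Midland reduction: the ethynyl group acts as the small substituent in the boat-like hydride transfer from the pinanyl borane, so the (S)-reagent should deliver the (8S)-alcohol by reagent control, as in the reduction of 1-octyn-3-one, and the fast reduction of the ynone should outrun any hydroboration of the terminal vinyl group.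

Step 12
Reactants: 18 propargylic alcohol
Product: 20 (Z)-iodoalkene allylic alcohol (C7 methyl; C6 iodide cis to C8), via alkenylmagnesium alkoxide 19 (not isolated)
Conditions: MeMgBr (4 equiv), CuI (20 mol%), THF, −20 °C → rt; then I2, −78 → 0 °C
Reagents that add atoms: methylmagnesium bromide, C[Mg]Br; iodine, II
Why: Copper-catalysed anti-carbomagnesiation of the magnesium propargylic alkoxide places methyl on C7 and magnesium on C6 within a five-membered alkoxide chelate, and iodinolysis with retention should give the Z-iodoalkene with iodine cis to C8.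

Step 13
Reactants: 20 allylic alcohol
Product: 21 C8 triethylsilyl ether
Conditions: TESCl, imidazole, DMAP (cat.), CH2Cl2, 0 °C
Reagents that add atoms: chlorotriethylsilane, CC[Si](Cl)(CC)CC
Why: Silylation masks the allylic C8 hydroxyl as a TES ether, a group that is stable to the next four steps and removable beside TBDPS and acetate.

Step 14
Reactants: 21 PMB ether
Product: 22 C2 alcohol (PMB removed)
Conditions: DDQ, CH2Cl2/pH 7 buffer, 0 °C
Reagents that add atoms: none
Why: DDQ oxidises the electron-rich PMB ether by hydride abstraction and hydrolysis, which should free the C2 hydroxyl without touching the alkenyl iodide, the silyl ethers or the isolated alkenes.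

Step 15
Reactants: 22 homoallylic alcohol
Product: 24 cyclic butyl alkenylboronate (six-membered 1,2-oxaborinine O–B–C5=C4–C3–C2), via mixed vinylboronate 23 (not isolated)
Conditions: CH2=CHB(OBu)2, toluene, 40 °C, BuOH removed under vacuum; then second-generation Grubbs catalyst RuCl2(=CHPh)(H2IMes)(PCy3) (10 mol%), toluene, 60 °C
Reagents that add atoms: dibutyl vinylboronate, C=CB(OCCCC)OCCCC
Why: Boron-tethered ring-closing metathesis: transesterification hangs a vinylboronate on the C2 oxygen and metathesis with the C3 vinyl group closes a six-membered ring that can only hold a cis C4=C5 bond, so the Z-alkenylboron partner is made without alkyne chemistry.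

Step 16
Reactants: 24 cyclic alkenylboronate
Product: 25 ten-membered (4Z,6Z)-diene with free C2–OH (C8–OTES; C15–OTBDPS)
Conditions: Pd(PPh3)4 (20 mol%), TlOEt, THF/H2O (4:1), rt, 2 mM, slow addition
Reagents that add atoms: none
Why: Intramolecular Suzuki–Miyaura coupling: oxidative addition of zerovalent palladium into the C6–I bond, base-accelerated transmetalation of the cyclic alkenylboronate and reductive elimination should form C5–C6 with retention at both alkenes, closing the ten-membered ring as its Z,Z-diene (the two arms are held cis on the cyclohexene and high dilution suppresses oligomers) and releasing the C2 hydroxyl.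

Step 17
Reactants: 25 C2 alcohol
Product: 26 C2 acetate
Conditions: Ac2O, DMAP, pyridine, CH2Cl2, rt
Reagents that add atoms: acetic anhydride, CC(=O)OC(C)=O
Why: DMAP-catalysed acetylation turns the C2 hydroxyl into the leaving group needed in step 20, and a homoallylic acetate is inert to the steps in between.

Step 18
Reactants: 26 TES ether
Product: 27 ten-membered (4Z,6Z)-diene with free C8–OH (C2–OAc; C15–OTBDPS)
Conditions: HF·pyridine, pyridine, THF, 0 °C
Reagents that add atoms: none
Why: Buffered HF·pyridine should cleave the secondary TES ether much faster than the primary TBDPS ether and leave the acetate and the diene untouched, exposing the C8 hydroxyl that is to steer oxygen in the next step.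

Step 19
Reactants: 27 ten-membered Z,Z-diene; 28 dioxygen
Product: 29 bridged endoperoxide (C4–O–O–C7 1,2-dioxine; 7S; C5=C6 cis; C8–OH free)
Conditions: O2 (1 atm), tetraphenylporphyrin (1 mol%), visible light, CH2Cl2, −30 °C
Reagents that add atoms: none
Why: Energy transfer from photoexcited tetraphenylporphyrin generates singlet oxygen, which adds suprafacially as the 2π component across the s-cis C4=C5–C6=C7 diene in a concerted [4+2] cycloaddition that forms the C4–O and C7–O bonds at once. The closest known reactions are the photooxygenation of cyclic 1,3-dienes such as 1,3-cycloheptadiene and 1,3-cyclooctadiene to bridged endoperoxides and the hydroxyl-directed [4+2] photooxygenation of chiral dienols. The six-membered 1,2-dioxine ring (C4, C5, C6, C7, O, O) closes by cycloaddition and spans the ten-membered ring on the face opposite the C3–C2–C1–C10–C9–C8 bridge, leaving C5=C6 cis. C7 is controlled by C8: allylic 1,3-strain with C5 keeps H8 in the diene plane, which puts C9 on the inner face and the C8 hydroxyl on the outer face, so oxygen, hydrogen-bonded to that hydroxyl in the aprotic solvent, should enter from outside and give the 7S configuration, while C4 is set together with C7 by the suprafacial addition and is erased in step 20. The step needs cycloaddition to outrun ene reactions at C11=C12 and at the C7 methyl group and needs attack on one diene face: the ring holds the diene near s-cis, the allylic hydroxyl accelerates and directs the addition at low temperature, C3 is kept sp3 so that no electrocyclisable triene exists, and the 3R configuration places H3 in the diene plane in the same ring conformer.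

Step 20
Reactants: 29 endoperoxide
Product: 32 furanoid hemiketal with C2=C3 (C4–OH; C8–OH free; C15–OTBDPS), via hydroxy enone acetate 30 (not isolated), via hydroxy dienone 31 (not isolated)
Conditions: Et3N, CH2Cl2, 0 °C → rt; then DBU, rt
Reagents that add atoms: none
Why: Kornblum–DeLaMare rearrangement followed by E1cB elimination: Et3N removes the only peroxide α-hydrogen (C4–H, C7 being quaternary) so the O–O bond breaks to the C4 ketone and the C7 hydroxyl, DBU then enolises the ketone toward C3 and expels the C2 acetate (a far better leaving group than the C15 silyloxy) to form C2=C3 in its ring-compatible cis geometry, and the C7 hydroxyl, held next to the ketone by the cis C5=C6 bond, closes the dihydrofuran hemiketal whose C4 configuration is dictated by the bridge.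

Step 21
Reactants: 32 hemiketal
Product: 33 furanoid methyl ketal (C4–OMe; C8–OH free)
Conditions: PPTS (cat.), MeOH, rt
Reagents that add atoms: methanol, CO
Why: Acid-catalysed ketal exchange through the doubly allylic oxocarbenium ion should give the furanoid methyl ketal, the ring form of the natural congeners, which masks the hemiketal hydroxyl and leaves C8–OH as the only free alcohol (any pyranoid hemiketal tautomer of 32 converges here).

Step 22
Reactants: 33 methyl ketal alcohol; 34 (E)-N-methylurocanic acid
Product: 35 C8 N-methylurocanate (C4–OMe; C15–OTBDPS)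
Conditions: DCC, DMAP, CH2Cl2/DMF, rt → 40 °C
Reagents that add atoms: none
Why: Steglich esterification (carbodiimide activation with DMAP acyl transfer) acylates the single free, hindered secondary C8 hydroxyl with retention at C8 and keeps the E geometry of the urocanate.

Step 23
Reactants: 35 protected ester
Product: 37 target compound CNP0196085.1, via desilylated methyl ketal 36 (not isolated)
Conditions: HF·pyridine, pyridine, THF, 0 °C → rt; then CSA (cat.), CH2Cl2/H2O, rt
Reagents that add atoms: water, O
Why: Fluoride cleaves the C15 TBDPS ether and mild aqueous acid then hydrolyses the labile allylic methyl ketal back to the hemiketal through the same oxocarbenium ion, the bridge again fixing C4, under conditions that the urocanate ester and the three ring alkenes should survive.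

**Compound list**

1 | (R)-(−)-α-phellandrene | CC1=CC[C@H](C(C)C)C=C1 | starting material
2 | trichloroacetyl chloride | ClC(=O)C(Cl)(Cl)Cl | starting material
3 | dichloroketene | ClC(Cl)=C=O | intermediate
4 | 8,8-dichloro-2-methyl-5-(propan-2-yl)bicyclo[4.2.0]oct-2-en-7-one (cis-fused, anti to isopropyl, C=O on C1, CCl2 on C10) | CC1=CC[C@H](C(C)C)[C@@H]2[C@H]1C(Cl)(Cl)C2=O | intermediate
5 | 2-methyl-5-(propan-2-yl)bicyclo[4.2.0]oct-2-en-7-one | CC1=CC[C@H](C(C)C)[C@@H]2[C@H]1CC2=O | intermediate
6 | 8-[(E)-(dimethylamino)methylidene]-2-methyl-5-(propan-2-yl)bicyclo[4.2.0]oct-2-en-7-one | CC1=CC[C@H](C(C)C)[C@@H]2[C@H]1/C(=C\N(C)C)C2=O | intermediate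
7 | methyl 2-(2,2-dimethoxyethyl)-3-methyl-6-(propan-2-yl)cyclohex-3-ene-1-carboxylate (arms cis, both trans to isopropyl) | CC1=CC[C@H](C(C)C)[C@@H](C(=O)OC)[C@H]1CC(OC)OC | intermediate
8 | [2-(2,2-dimethoxyethyl)-3-methyl-6-(propan-2-yl)cyclohex-3-en-1-yl]methanol | CC1=CC[C@H](C(C)C)[C@@H](CO)[C@H]1CC(OC)OC | intermediate
9 | 4-vinyl-1,3-dioxolan-2-one | C=CC1COC(=O)O1 | starting material
10 | 2-(2,2-dimethoxyethyl)-3-methyl-6-(propan-2-yl)cyclohex-3-ene-1-carbaldehyde | CC1=CC[C@H](C(C)C)[C@@H](C=O)[C@H]1CC(OC)OC | intermediate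
11 | anti-(2R,3R)-diol: C1–CH(OH)–CH(CH2OH)–CH=CH2 arm, acetal arm unchanged | CC1=CC[C@H](C(C)C)[C@@H]([C@@H](O)[C@@H](CO)C=C)[C@H]1CC(OC)OC | intermediate
12 | C15 TBDPS ether of 11 | CC1=CC[C@H](C(C)C)[C@@H]([C@@H](O)[C@@H](CO[Si](c2ccccc2)(c2ccccc2)C(C)(C)C)C=C)[C@H]1CC(OC)OC | intermediate
13 | C2 PMB ether of 12 | CC1=CC[C@H](C(C)C)[C@@H]([C@@H](OCc2ccc(OC)cc2)[C@@H](CO[Si](c2ccccc2)(c2ccccc2)C(C)(C)C)C=C)[C@H]1CC(OC)OC | intermediate
14 | C8 aldehyde | CC1=CC[C@H](C(C)C)[C@@H]([C@@H](OCc2ccc(OC)cc2)[C@@H](CO[Si](c2ccccc2)(c2ccccc2)C(C)(C)C)C=C)[C@H]1CC=O | intermediate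
15 | ethynylmagnesium bromide | C#C[Mg]Br | starting material
16 | propargylic alcohol, mixture of C8 epimers | CC1=CC[C@H](C(C)C)[C@@H]([C@@H](OCc2ccc(OC)cc2)[C@@H](CO[Si](c2ccccc2)(c2ccccc2)C(C)(C)C)C=C)[C@H]1CC(O)C#C | intermediate
17 | terminal ynone | CC1=CC[C@H](C(C)C)[C@@H]([C@@H](OCc2ccc(OC)cc2)[C@@H](CO[Si](c2ccccc2)(c2ccccc2)C(C)(C)C)C=C)[C@H]1CC(=O)C#C | intermediate
18 | (8S)-propargylic alcohol | CC1=CC[C@H](C(C)C)[C@@H]([C@@H](OCc2ccc(OC)cc2)[C@@H](CO[Si](c2ccccc2)(c2ccccc2)C(C)(C)C)C=C)[C@H]1C[C@H](O)C#C | intermediate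
19 | (Z)-alkenylmagnesium bromide alkoxide (Mg on C6, Me on C7) | CC1=CC[C@H](C(C)C)[C@@H]([C@@H](OCc2ccc(OC)cc2)[C@@H](CO[Si](c2ccccc2)(c2ccccc2)C(C)(C)C)C=C)[C@H]1C[C@H](O[Mg]Br)/C(C)=C\[Mg]Br | intermediate
20 | (Z)-iodoalkene allylic alcohol (8S) | CC1=CC[C@H](C(C)C)[C@@H]([C@@H](OCc2ccc(OC)cc2)[C@@H](CO[Si](c2ccccc2)(c2ccccc2)C(C)(C)C)C=C)[C@H]1C[C@H](O)/C(C)=C\I | intermediate
21 | C8 TES ether of 20 | CC1=CC[C@H](C(C)C)[C@@H]([C@@H](OCc2ccc(OC)cc2)[C@@H](CO[Si](c2ccccc2)(c2ccccc2)C(C)(C)C)C=C)[C@H]1C[C@H](O[Si](CC)(CC)CC)/C(C)=C\I | intermediate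
22 | C2 alcohol (C8–OTES, C15–OTBDPS, Z-iodoalkene, C3 vinyl) | CC1=CC[C@H](C(C)C)[C@@H]([C@@H](O)[C@@H](CO[Si](c2ccccc2)(c2ccccc2)C(C)(C)C)C=C)[C@H]1C[C@H](O[Si](CC)(CC)CC)/C(C)=C\I | intermediate
23 | mixed butyl vinylboronate on the C2 oxygen | CC1=CC[C@H](C(C)C)[C@@H]([C@@H](OB(OCCCC)C=C)[C@@H](CO[Si](c2ccccc2)(c2ccccc2)C(C)(C)C)C=C)[C@H]1C[C@H](O[Si](CC)(CC)CC)/C(C)=C\I | intermediate
24 | cyclic butyl alkenylboronate (2-butoxy-3,6-dihydro-2H-1,2-oxaborinine, C4=C5 cis) | CC1=CC[C@H](C(C)C)[C@@H]([C@H]2OB(OCCCC)C=C[C@@H]2CO[Si](c3ccccc3)(c3ccccc3)C(C)(C)C)[C@H]1C[C@H](O[Si](CC)(CC)CC)/C(C)=C\I | intermediate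
25 | ten-membered (4Z,6Z)-diene, C2–OH, C8–OTES, C15–OTBDPS | CC1=CC[C@H](C(C)C)[C@H]2[C@@H](O)[C@@H](CO[Si](c3ccccc3)(c3ccccc3)C(C)(C)C)/C=C\C=C(\C)/[C@@H](O[Si](CC)(CC)CC)C[C@@H]12 | intermediate
26 | C2 acetate of 25 | CC1=CC[C@H](C(C)C)[C@H]2[C@@H](OC(C)=O)[C@@H](CO[Si](c3ccccc3)(c3ccccc3)C(C)(C)C)/C=C\C=C(\C)/[C@@H](O[Si](CC)(CC)CC)C[C@@H]12 | intermediate
27 | ten-membered (4Z,6Z)-diene, C2–OAc, C8–OH, C15–OTBDPS | CC1=CC[C@H](C(C)C)[C@H]2[C@@H](OC(C)=O)[C@@H](CO[Si](c3ccccc3)(c3ccccc3)C(C)(C)C)/C=C\C=C(\C)/[C@@H](O)C[C@@H]12 | intermediate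
28 | dioxygen | O=O | starting material
29 | bridged endoperoxide (C4–O–O–C7, 7S) | CC1=CC[C@H](C(C)C)[C@H]2[C@@H](OC(C)=O)[C@@H](CO[Si](c3ccccc3)(c3ccccc3)C(C)(C)C)[C@H]3C=C[C@](C)(OO3)[C@@H](O)C[C@@H]12 | intermediate
30 | hydroxy enone acetate (C4 ketone, cis C5=C6, C7–OH, C2–OAc) | CC1=CC[C@H](C(C)C)[C@H]2[C@@H](OC(C)=O)[C@@H](CO[Si](c3ccccc3)(c3ccccc3)C(C)(C)C)C(=O)/C=C\[C@](C)(O)[C@@H](O)C[C@@H]12 | intermediate
31 | hydroxy dienone (C2=C3, C4 ketone, cis C5=C6, C7–OH) | CC1=CC[C@H](C(C)C)[C@H]2/C=C(/CO[Si](c3ccccc3)(c3ccccc3)C(C)(C)C)C(=O)/C=C\[C@](C)(O)[C@@H](O)C[C@@H]12 | intermediate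
32 | furanoid hemiketal (C4–OH, C8–OH, C15–OTBDPS) | CC1=CC[C@H](C(C)C)[C@H]2/C=C(/CO[Si](c3ccccc3)(c3ccccc3)C(C)(C)C)[C@@]3(O)C=C[C@](C)(O3)[C@@H](O)C[C@@H]12 | intermediate
33 | furanoid methyl ketal (C4–OMe, C8–OH, C15–OTBDPS) | CC1=CC[C@H](C(C)C)[C@H]2/C=C(/CO[Si](c3ccccc3)(c3ccccc3)C(C)(C)C)[C@@]3(OC)C=C[C@](C)(O3)[C@@H](O)C[C@@H]12 | intermediate
34 | (E)-3-(1-methyl-1H-imidazol-4-yl)acrylic acid (N-methylurocanic acid) | OC(=O)/C=C/c1cn(C)cn1 | starting material
35 | C8 N-methylurocanate, C4–OMe, C15–OTBDPS | CC1=CC[C@H](C(C)C)[C@H]2/C=C(/CO[Si](c3ccccc3)(c3ccccc3)C(C)(C)C)[C@@]3(OC)C=C[C@](C)(O3)[C@@H](OC(=O)/C=C/c3cn(C)cn3)C[C@@H]12 | intermediate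
36 | C8 N-methylurocanate, C4–OMe, C15–OH | CC1=CC[C@H](C(C)C)[C@H]2/C=C(/CO)[C@@]3(OC)C=C[C@](C)(O3)[C@@H](OC(=O)/C=C/c3cn(C)cn3)C[C@@H]12 | intermediate
37 | CNP0196085.1 | CC1=CC[C@H](C(C)C)[C@H]2/C=C(/CO)[C@@]3(O)C=C[C@](C)(O3)[C@@H](OC(=O)/C=C/c3cn(C)cn3)C[C@@H]12 | target

**Step count and risks**

Total step count: 23. Longest linear sequence: 23 steps (1 → 37).

Steps most likely to fail:

1. Step 19. The twisted ten-membered diene reaches its s-cis geometry only with strain, so ene-type oxidation at the trisubstituted C11=C12 alkene and at the C7 methyl group may run faster than the cycloaddition, and oxygen may enter on the inner face after a ring flip.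

2. Step 16. Intermolecular coupling and protodeboronation may outpace closure of the strained ring. Fallback: the ring is closed at C4=C5 by metathesis instead of at C5–C6 by cross-coupling. From 22, Stille coupling with tributyl(vinyl)stannane (Pd(PPh3)4, CuI, DMF) turns the alkenyl iodide into the terminal diene of the triene F1. Ring-closing metathesis with the second-generation Grubbs catalyst at high dilution then joins the C3 vinyl group to the diene terminus (cis in a ten-membered ring) and returns to 25.

3. Step 20. Under base the free C8 alkoxide may push out the O–O bond with cleavage of C7–C8 before the C4 hydrogen is removed, and the acetate elimination may stall while the ketone is parked in hemiketal tautomers that involve the C8 hydroxyl. Fallback: from 29, TESOTf/2,6-lutidine caps the C8 hydroxyl to give the silylated endoperoxide F2. Et3N then DBU open the peroxide and eliminate the acetate to give the silylated hemiketal F3, in which only the furanoid form is possible. The PPTS/MeOH conditions of step 21 then remove the TES group while forming the methyl ketal, rejoining the route at 33.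

Further compounds

F1 | step 16 | triene (C3 vinyl; C8–C7(Me)=C6–C5=CH2 with Z C6=C7) | CC1=CC[C@H](C(C)C)[C@@H]([C@@H](O)[C@@H](CO[Si](c2ccccc2)(c2ccccc2)C(C)(C)C)C=C)[C@H]1C[C@H](O[Si](CC)(CC)CC)/C(C)=C\C=C
F2 | step 20 | C8 TES ether of endoperoxide 29 | CC1=CC[C@H](C(C)C)[C@H]2[C@@H](OC(C)=O)[C@@H](CO[Si](c3ccccc3)(c3ccccc3)C(C)(C)C)[C@H]3C=C[C@](C)(OO3)[C@@H](O[Si](CC)(CC)CC)C[C@@H]12
F3 | step 20 | C8 TES ether of hemiketal 32 | CC1=CC[C@H](C(C)C)[C@H]2/C=C(/CO[Si](c3ccccc3)(c3ccccc3)C(C)(C)C)[C@@]3(O)C=C[C@](C)(O3)[C@@H](O[Si](CC)(CC)CC)C[C@@H]12
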